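**The partner.** The partner couples with both substrates, faster with the left-handed one, and I ask how much of that lead survives between the two product peaks.

| setting | elm | alder | oak | maple |
|---|---|---|---|---|
| left-handed substrate | 14 mM | 14 mM | 14 mM | 14 mM |
| solid reagent | 30.8 mM | 30.8 mM | 30.8 mM | 30.8 mM |
| right-handed substrate | 14 mM | 14 mM | 14 mM | 14 mM |
| temperature | 75 °C | 60 °C |  | 45 °C |
| time | 6.0 h | 6.0 h | 6.0 h | 6.0 h |
| remark |  |  | at 45 °C until 3.0 h, from then on at 75 °C |  |

- which flask leads in excess of left-handed product over right-handed product ("all alike" within 1.5 percentage points) (elm / alder / oak / maple / all alike)
- excess of left-handed product over right-handed product at the end, elm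
- excess of left-handed product over right-handed product at the end, alder
- excess of left-handed product over right-handed product at the end, oak
- excess of left-handed product over right-handed product at the end, maple

- partner is single-handed; left-handed substrate and right-handed substrate are mirror images of each other, charged as a racemate, each of them at the stated concentration
- as a solid, counted per litre of solution: solid reagent
- all constants are for 60 °C and move with temperature by the activation energies and enthalpies
- at the start none of the solid reagent is in solution
- an excess is the difference of the two amounts in percent of their sum
- an excess is below zero if the other one leads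
- the handed part of partner does not stay in what it makes, so the products of the two hands are mirror images too

    partner + left-handed substrate → left-handed product (k1 = 5.5 /M/h, Ea1 = 85.0 kJ/mol)
    partner + right-handed substrate → right-handed product (k2 = 0.60 /M/h, Ea2 = 78.0 kJ/mol)
    left-handed substrate ⇌ achiral form (K3 = 0.059, k3 = 0.096 /h, Ea3 = 121 kJ/mol, ΔH3 = −53.0 kJ/mol)
    right-handed substrate ⇌ achiral form (K3 = 0.059, k3 = 0.096 /h, Ea3 = 121 kJ/mol, ΔH3 = −53.0 kJ/mol)
    solid reagent ⇌ partner, rate k5*(cs5 - [partner]) while solid is left; crystals form when [partner] > cs5 (cs5 = 2.4 mM, k5 = 4.3 /h)
    left-handed product ⇌ right-handed product (k6 = 0.13 /h, Ea6 = 100 kJ/mol)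
    (constants at 60 °C)

**Steady feed.** [partner] rises towards 2.4 mM with a half-life of 0.161 h, which is short against the run. In elm a substrate enters the achiral form, where it can change hands, with a forward half-life of 1.10 h, and the left-handed coupling at [partner] of 2.4 mM uses it up with a half-life of 14.0 h, which is longer. In maple that coupling takes about 1.86 % of the left-handed substrate over the run. So I hold the two substrates nearly equal and the couplings nearly steady and pseudo-first-order. Kinetic control then gives an excess s, the difference of the two coupling constants over their sum, which follows from the selectivity factor. Thermodynamic control gives zero.

**The count.** Racemisation of the products relaxes with a half-life of 0.563 h in elm, short against 6.0 h. I count x, the run time in units of that relaxation, which is 7.39 for elm. With steady making, the difference between the products levels off while their sum grows straight. So the excess is s times one minus exp(−x), divided by x.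

**Elm's curve.** In elm the right-handed coupling runs at 0.0978 of the left-handed one, so the excess starts at 82.2 %. The knee, where x reaches one, comes at 0.812 h, and the excess there is 52.0 %. Past it the difference stands level and the growing sum dilutes it, so elm ends near 11.1 %.

**Other flasks.** Alder counts 1.56, with s at 80.3 %, which gives 40.7 %. Maple counts 0.284. Its ratio of constants is 0.123, so s is 78.1 % and I get 68.0 %, the highest of mine. Oak is cold until 3.0 h, when its left-handed coupling runs at 0.0627 of its hot speed. Its hot stretch counts 3.69, which shrinks the cold difference to 0.0250 of itself, so I drop that difference and keep the cold product in the sum. That gives oak 20.4 %.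

**The result.** The forecast names maple, with 10 % for elm, 38.5 % for alder, 19 % for oak and 67.5 % for maple, on the ground that racemization “erases excess quickly when hot”. The simulation gives 10.8 % for elm, 40.9 % for alder, 19.7 % for oak and 68.1 % for maple, so maple leads.

**Hotter neighbour.** A repeat of elm at 90 °C counts 30.8, which is 4.17 times elm's 7.39. Its ratio of constants is 0.0885, so s is 83.7 % and the same reckoning gives 2.72 %. At 6.00 h that flask holds 63 % of its charged left-handed substrate, with left-handed product at 17.9 % and right-handed product at 17.1 %. Its excess is 2.33 %, which is 0.39 percentage points less than my figure.

The numbers of this flask were drawn at random within sensible limits; no experiment stands behind them.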